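**Plan**

1. Numbering (briarane): six-membered ring C1, C10–C14 (C1 = C–CH3, C10 = ring-fusion CH); ten-membered ring C1–C10; C15 and C20 = methyls on C1 and C11; C16 = ester carbon on C5; C17–C19 = lactone CH(CH3)–C=O.
2. Retrosynthetic cuts, in order: O9–acetyl; lactone O7–C19 and C5=C6 (olefination that closes the ten-membered ring); C1–C2 (aldol); C10–C11 together with C12–C13 (cycloaddition); C10=C1 (Wittig); C8–C17 (ester aldol on a 3-ulose from D-glucose).
3. Enabling feature: in the cyclohexane ring the oxygens on C14 and C12 are 1,3-related and C11 carries a one-carbon branch next to ring-fusion C10. The ring is therefore the adduct of a 2-silyloxydiene C13=C14(OSiEt3)–C1(CH3)=C10 and an alkene C11=C12 that is activated by C20 as an ester and carries boron in place of O12. The C14=C1 silyl enol ether left behind then builds the quaternary C1.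
4. Forward order: furanose template holding C6–C9 (O9 = ring oxygen; the acetonide masks C6 and O7; removed in step 14) → cyclohexane (step 6) → ten-membered ring, then γ-lactone (step 15).
5. Stereochemistry: C7 and C9 from D-glucose; C8 and C17 from enolate addition to the convex face of the ulose; C10, C11, C12 in the cycloaddition (C9 through allylic strain, endo rule, alkene geometry); C1 anti to the C10 substituent and C2 in the aldol; C14 by 1,3-syn reduction; C5=C6 geometry from the olefination.

Key step: step 6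

**Remarks**

- Reagents 8 and 11 are taken as purchased materials.
- Compound 18 is used as a mixture of C5 epimers and 23 as an anomeric mixture; these centres are written without configuration and disappear in step 15.
- "Fur" = the 1,2-O-isopropylidene-α-D-ribofuranos-4-yl group of 10, bonded through sugar C4 (= C9), with the 3-C-[(2R)-1-tert-butoxy-1-oxopropan-2-yl] branch (C17–C19) and the 3-O-triethylsilyl ether (O8).
- On the six-membered ring, β is the face of the C15 methyl.

**Route**

Step 1
Reactants: 1 1,2:5,6-di-O-isopropylidene-α-D-glucofuranose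
Product: 2 1,2:5,6-di-O-isopropylidene-α-D-ribo-hexofuranos-3-ulose
Conditions: Dess–Martin periodinane, CH2Cl2, rt
Reagents that add atoms: none
Why: Dess–Martin oxidation of the only free hydroxyl should give the 3-ulose without touching the acetonides; no stereocentre is formed, the future C8 becoming trigonal.

Step 2
Reactants: 2 1,2:5,6-di-O-isopropylidene-α-D-ribo-hexofuranos-3-ulose; 3 tert-butyl propanoate
Product: 5 3-C-[(2R)-1-tert-butoxy-1-oxopropan-2-yl]-1,2:5,6-di-O-isopropylidene-α-D-allofuranose, via lithium (Z)-enolate 4 (not isolated)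
Conditions: lithium diisopropylamide, THF/DMPU, −78 °C; then 2, −78 °C; AcOH quench at −78 °C
Reagents that add atoms: none
Why: Ester-enolate aldol addition to the ketone, in which the enolate attacks the convex β-face of the cis-fused furanose–dioxolane bicycle (opposite the 1,2-acetonide) and so sets C8 in the allo configuration, while a closed Zimmerman–Traxler chair of the Z(O)-enolate with the ester over the less hindered sugar C2–H side is expected to place the C18 methyl as drawn (17R), a centre that stays correctable because it is α to a carbonyl.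

Step 3
Reactants: 5 3-C-[(2R)-1-tert-butoxy-1-oxopropan-2-yl]-1,2:5,6-di-O-isopropylidene-α-D-allofuranose
Product: 7 3-C-[(2R)-1-tert-butoxy-1-oxopropan-2-yl]-1,2-O-isopropylidene-α-D-ribo-pentodialdo-1,4-furanose, via 5,6-diol 6 (not isolated)
Conditions: H5IO6, EtOAc, rt
Reagents that add atoms: none
Why: Periodic acid should hydrolyse the terminal 5,6-acetonide selectively (the 1,2-acetonide of the cis-fused bicycle is far more stable) and cleave the freed glycol in the same flask (Malaprade cleavage), giving the C10 aldehyde with C9 untouched.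

Step 4
Reactants: 7 3-C-[(2R)-1-tert-butoxy-1-oxopropan-2-yl]-1,2-O-isopropylidene-α-D-ribo-pentodialdo-1,4-furanose; 8 3-(triphenyl-λ5-phosphanylidene)butan-2-one
Product: 9 (E)-enone (sugar C4 bearing the C10H=C1(CH3)–C14(=O)–C13H3 chain)
Conditions: PhMe, 80 °C
Reagents that add atoms: none
Why: Wittig olefination with a stabilised α-methyl acyl ylide is neutral, so the α-alkoxy aldehyde should not epimerise at C9, and it is E-selective, placing C9 trans to the acetyl group and cis to the C15 methyl as the cycloaddition requires.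

Step 5
Reactants: 9 (E)-enone
Product: 10 bis-silylated 2-silyloxydiene C13H2=C14(OSiEt3)–C1(CH3)=C10H–Fur
Conditions: Et3SiOTf (3 equiv), Et3N, CH2Cl2, −78 → 0 °C
Reagents that add atoms: triethylsilyl trifluoromethanesulfonate, CC[Si](CC)(CC)OS(=O)(=O)C(F)(F)F
Why: Soft enolisation of the methyl ketone, the only enolisable α-position, should give the cross-conjugated 2-silyloxydiene while the same reagent caps the tertiary C8 hydroxyl; no stereocentre changes.

Step 6
Reactants: 10 bis-silylated 2-silyloxydiene; 11 ethyl (2E)-3-(4,4,5,5-tetramethyl-1,3,2-dioxaborolan-2-yl)prop-2-enoate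
Product: 12 cycloadduct (cyclohexene with C14(OSiEt3)=C1(CH3); C10-Fur β; C11-CO2Et β; C12-pinacolboryl α)
Conditions: Me2AlCl (1.2 equiv), CH2Cl2, −78 → −30 °C; Et3N, then aq. NaHCO3
Reagents that add atoms: none
Why: Lewis-acid-promoted normal-demand Diels–Alder reaction (closest type: Me2AlCl-promoted cycloadditions of 2-silyloxy-1,3-dienes with acrylates), concerted but asynchronous, in which the nucleophilic diene terminus C13 (next to the silyloxy carbon) bonds to the boron-bearing β-carbon C12 and C10 bonds to the ester-bearing C11, so the ester ends para to the silyloxy group. The cyclohexene ring closes in one suprafacial–suprafacial [4+2] event and leaves the C14=C1 silyl enol ether in place for step 11. C10 is controlled by the sugar centre C9: allylic 1,3-strain with the cis C15 methyl holds C9–H in the diene plane, so the two diene faces are flanked by the ring oxygen O9 and by the fully substituted C8, and the dienophile should add past O9. C11 follows from the endo orientation of the aluminium-complexed ester (cis to the furanosyl group on C10) with the bulky pinacolboryl group exo, and C12 follows from the E geometry of 11 (boron trans to the ester). The step needs regio-, endo- and facial selectivity together; they are secured by the 2-silyloxy group, by complexation of the acrylate carbonyl, and by the conformational lock at C9 respectively.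

Step 7
Reactants: 12 cycloadduct
Product: 13 primary alcohol (C11–CH2OH)
Conditions: i-Bu2AlH (2.5 equiv), CH2Cl2, −78 °C; Rochelle salt work-up
Reagents that add atoms: none
Why: i-Bu2AlH reduction should convert the unhindered ethyl ester into the primary alcohol, while the tert-butyl ester (α-branched, next to quaternary C8), the silyl enol ether and the pinacol boronate are expected to be inert at −78 °C.

Step 8
Reactants: 13 primary alcohol
Product: 14 primary iodide (C11–CH2I)
Conditions: PPh3, I2, imidazole, CH2Cl2, 0 °C (I2 premixed with PPh3)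
Reagents that add atoms: iodine, II
Why: Appel-type (Garegg–Samuelsson) iodination of the only hydroxyl under imidazole buffering, with the iodine consumed as the phosphonium salt before the substrate is added so that the silyl enol ether is not iodinated.

Step 9
Reactants: 14 primary iodide
Product: 15 silyl enol ether with the C20 methyl on C11
Conditions: Bu3SnH, AIBN (cat.), PhMe, 80 °C
Reagents that add atoms: none
Why: Radical chain dehalogenation should turn the iodomethyl group into the C20 methyl, and C11 (set in step 6) is not touched because the radical is exocyclic.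

Step 10
Reactants: 16 trimethyl phosphonoacetate; 17 acrolein
Product: 18 methyl 2-(dimethoxyphosphoryl)-5-oxopentanoate
Conditions: NaOMe (5 mol %), MeOH, 0 °C (16 in excess)
Reagents that add atoms: none
Why: Base-catalysed Michael addition of the phosphonoacetate carbanion to acrolein should give the C2–C5/C16 building block, which cannot olefinate itself because that would form a cyclobutene.

Step 11
Reactants: 15 silyl enol ether with the C20 methyl; 18 methyl 2-(dimethoxyphosphoryl)-5-oxopentanoate
Product: 19 aldol (C14 ketone; quaternary C1; (2R)-carbinol; phosphonoacetate chain)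
Conditions: BF3·OEt2 (3 equiv), CH2Cl2, −78 °C; aq. NaHCO3
Reagents that add atoms: none
Why: Mukaiyama aldol addition of the tetrasubstituted silyl enol ether should create the quaternary C1 by attack on the α-face, anti to the pseudoaxial furanosyl group on the neighbouring C10, and an open antiperiplanar transition state with the aldehyde chain next to the small C15 methyl instead of C10 is expected to give the 2R carbinol.

Step 12
Reactants: 19 aldol
Product: 21 triol (2R, 12α, 14α hydroxyls), via boronate diol 20 (not isolated)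
Conditions: Et2BOMe, NaBH4, THF/MeOH (4:1), −78 → −40 °C; then NaBO3·4H2O, THF/H2O, rt
Reagents that add atoms: sodium perborate, [Na+].OO[B-](O)(O)O
Why: Narasaka–Prasad reduction, in which hydride should add to the C14 carbonyl held in the diethylboron chelate of the C2 hydroxyl from the β-face (away from the chelate arm and the α-oriented boronate on C12) to give the 1,3-syn (2R,14S) diol, followed by an oxidative work-up that converts C12–B into C12–OH with retention.

Step 13
Reactants: 21 triol
Product: 22 triacetate (C2, C12, C14)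
Conditions: Ac2O, pyridine, DMAP, CH2Cl2, rt → 40 °C
Reagents that add atoms: acetic anhydride, CC(=O)OC(C)=O
Why: DMAP-catalysed acetylation should esterify the three secondary hydroxyls, the only free OH groups (O8 is silylated), installing three of the four acetates of the target.

Step 14
Reactants: 22 triacetate
Product: 23 lactol acid (C6 hemiacetal; free C7–OH and C8–OH; C19 acid)
Conditions: CF3CO2H/H2O (9:1), 0 °C → rt
Reagents that add atoms: none
Why: Acidolysis should remove the 1,2-O-isopropylidene group (unmasking C6 as the furanose lactol and the C7 hydroxyl), the tert-butyl ester and the tertiary silyl ether in one operation, while acetates and the dimethyl phosphonate are expected to survive aqueous trifluoroacetic acid.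

Step 15
Reactants: 23 lactol acid
Product: 25 9-O-deacetyl target (7,19-lactone; free 8- and 9-OH), via ring-closed dihydroxy acid 24 (not isolated)
Conditions: LiCl, DBU, MeCN (1 mM), rt; then PPTS, CH2Cl2, rt
Reagents that add atoms: none
Why: Intramolecular Horner–Wadsworth–Emmons reaction under Masamune–Roush conditions, in which the lactol reacts through its open hydroxy-aldehyde form, should close the ten-membered ring with the ester trans to C7 (the ring-cis geometry, also the intrinsic preference of α-substituted phosphonoacetates) and release the C9 hydroxyl, after which acid is expected to close the γ-lactone from the C19 acid onto the less hindered allylic C7 hydroxyl, C17 keeping the configuration with its methyl trans to the C9 branch.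

Step 16
Reactants: 25 9-O-deacetyl target
Product: 26 CNP0230222.1
Conditions: Ac2O, pyridine, DMAP (cat.), CH2Cl2, rt
Reagents that add atoms: acetic anhydride, CC(=O)OC(C)=O
Why: Acetylation of the remaining secondary C9 hydroxyl should complete the target, the tertiary C8 hydroxyl not being acylated under these conditions.

**Compound list**

1 | 1,2:5,6-di-O-isopropylidene-α-D-glucofuranose | O[C@@H]1[C@H]2OC(C)(C)O[C@H]2O[C@@H]1[C@H]1COC(C)(C)O1 | starting material
2 | 1,2:5,6-di-O-isopropylidene-α-D-ribo-hexofuranos-3-ulose | O=C1[C@H]2OC(C)(C)O[C@H]2O[C@@H]1[C@H]1COC(C)(C)O1 | intermediate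
3 | tert-butyl propanoate | CCC(=O)OC(C)(C)C | starting material
4 | lithium (Z)-enolate of tert-butyl propanoate (methyl cis to OLi) | [Li+].C/C=C(\[O-])OC(C)(C)C | intermediate
5 | 3-C-[(2R)-1-tert-butoxy-1-oxopropan-2-yl]-1,2:5,6-di-O-isopropylidene-α-D-allofuranose | CC(C)(C)OC(=O)[C@H](C)[C@@]1(O)[C@H](O[C@@H]2OC(C)(C)O[C@@H]21)[C@H]1COC(C)(C)O1 | intermediate
6 | 3-C-[(2R)-1-tert-butoxy-1-oxopropan-2-yl]-1,2-O-isopropylidene-α-D-allofuranose (5,6-diol) | CC(C)(C)OC(=O)[C@H](C)[C@@]1(O)[C@H](O[C@@H]2OC(C)(C)O[C@@H]21)[C@H](O)CO | intermediate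
7 | 3-C-[(2R)-1-tert-butoxy-1-oxopropan-2-yl]-1,2-O-isopropylidene-α-D-ribo-pentodialdo-1,4-furanose | CC(C)(C)OC(=O)[C@H](C)[C@@]1(O)[C@H](O[C@@H]2OC(C)(C)O[C@@H]21)C=O | intermediate
8 | 3-(triphenyl-λ5-phosphanylidene)butan-2-one | CC(=O)C(C)=P(c1ccccc1)(c1ccccc1)c1ccccc1 | starting material
9 | (5E)-3-C-[(2R)-1-tert-butoxy-1-oxopropan-2-yl]-5,6,8-trideoxy-1,2-O-isopropylidene-6-C-methyl-α-D-ribo-oct-5-enofuranos-7-ulose (sugar C5=C6 is C10=C1) | CC(C)(C)OC(=O)[C@H](C)[C@@]1(O)[C@H](O[C@@H]2OC(C)(C)O[C@@H]21)/C=C(\C)C(C)=O | intermediate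
10 | (5E)-3-C-[(2R)-1-tert-butoxy-1-oxopropan-2-yl]-5,6,8-trideoxy-1,2-O-isopropylidene-6-C-methyl-3,7-bis-O-triethylsilyl-α-D-ribo-octa-5,7-dienofuranose | CC(C)(C)OC(=O)[C@H](C)[C@@]1(O[Si](CC)(CC)CC)[C@H](O[C@@H]2OC(C)(C)O[C@@H]21)/C=C(\C)C(=C)O[Si](CC)(CC)CC | intermediate
11 | ethyl (2E)-3-(4,4,5,5-tetramethyl-1,3,2-dioxaborolan-2-yl)prop-2-enoate | CCOC(=O)/C=C/B1OC(C)(C)C(C)(C)O1 | starting material
12 | cycloadduct: cyclohexene C1(CH3)=C14(OSiEt3)–C13H2–C12H(pinacolboryl, α)–C11H(CO2Et, β)–C10H(Fur, β) | CC(C)(C)OC(=O)[C@H](C)[C@@]1(O[Si](CC)(CC)CC)[C@H](O[C@@H]2OC(C)(C)O[C@@H]21)[C@H]1[C@@H](C(=O)OCC)[C@H](B2OC(C)(C)C(C)(C)O2)CC(O[Si](CC)(CC)CC)=C1C | intermediate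
13 | as 12 with CH2OH on C11 (β) | CC(C)(C)OC(=O)[C@H](C)[C@@]1(O[Si](CC)(CC)CC)[C@H](O[C@@H]2OC(C)(C)O[C@@H]21)[C@H]1[C@@H](CO)[C@H](B2OC(C)(C)C(C)(C)O2)CC(O[Si](CC)(CC)CC)=C1C | intermediate
14 | as 12 with CH2I on C11 (β) | CC(C)(C)OC(=O)[C@H](C)[C@@]1(O[Si](CC)(CC)CC)[C@H](O[C@@H]2OC(C)(C)O[C@@H]21)[C@H]1[C@@H](CI)[C@H](B2OC(C)(C)C(C)(C)O2)CC(O[Si](CC)(CC)CC)=C1C | intermediate
15 | as 12 with CH3 (C20) on C11 (β) | CC(C)(C)OC(=O)[C@H](C)[C@@]1(O[Si](CC)(CC)CC)[C@H](O[C@@H]2OC(C)(C)O[C@@H]21)[C@H]1[C@@H](C)[C@H](B2OC(C)(C)C(C)(C)O2)CC(O[Si](CC)(CC)CC)=C1C | intermediate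
16 | trimethyl phosphonoacetate (methyl 2-(dimethoxyphosphoryl)acetate) | COC(=O)CP(=O)(OC)OC | starting material
17 | acrolein (prop-2-enal) | C=CC=O | starting material
18 | methyl 2-(dimethoxyphosphoryl)-5-oxopentanoate (racemic) | COC(=O)C(CCC=O)P(=O)(OC)OC | intermediate
19 | aldol: C14 ketone; C1 quaternary with 1β-CH3 and 1α-[(1R)-1-hydroxy-4-(dimethoxyphosphoryl)-5-methoxy-5-oxopentyl] chain (C2–C5, C16); C10-Fur β; 11β-CH3; 12α-pinacolboryl | CC(C)(C)OC(=O)[C@H](C)[C@@]1(O[Si](CC)(CC)CC)[C@H](O[C@@H]2OC(C)(C)O[C@@H]21)[C@H]1[C@@H](C)[C@H](B2OC(C)(C)C(C)(C)O2)CC(=O)[C@]1(C)[C@H](O)CCC(C(=O)OC)P(=O)(OC)OC | intermediate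
20 | as 19 with 14α-OH (14S) in place of the ketone, boronate intact (present in the flask as its diethylboron chelate) | CC(C)(C)OC(=O)[C@H](C)[C@@]1(O[Si](CC)(CC)CC)[C@H](O[C@@H]2OC(C)(C)O[C@@H]21)[C@H]1[C@@H](C)[C@H](B2OC(C)(C)C(C)(C)O2)C[C@H](O)[C@]1(C)[C@H](O)CCC(C(=O)OC)P(=O)(OC)OC | intermediate
21 | triol: as 20 with 12α-OH in place of boron (2R, 12R, 14S hydroxyls) | CC(C)(C)OC(=O)[C@H](C)[C@@]1(O[Si](CC)(CC)CC)[C@H](O[C@@H]2OC(C)(C)O[C@@H]21)[C@H]1[C@@H](C)[C@H](O)C[C@H](O)[C@]1(C)[C@H](O)CCC(C(=O)OC)P(=O)(OC)OC | intermediate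
22 | 2,12,14-tri-O-acetate of 21 | CC(C)(C)OC(=O)[C@H](C)[C@@]1(O[Si](CC)(CC)CC)[C@H](O[C@@H]2OC(C)(C)O[C@@H]21)[C@H]1[C@@H](C)[C@H](OC(C)=O)C[C@H](OC(C)=O)[C@]1(C)[C@H](OC(C)=O)CCC(C(=O)OC)P(=O)(OC)OC | intermediate
23 | lactol acid: 22 without acetonide, tert-butyl and silyl groups (C6 hemiacetal, free C7–OH and C8–OH, C19 carboxylic acid) | OC(=O)[C@H](C)[C@@]1(O)[C@H](OC(O)[C@@H]1O)[C@H]1[C@@H](C)[C@H](OC(C)=O)C[C@H](OC(C)=O)[C@]1(C)[C@H](OC(C)=O)CCC(C(=O)OC)P(=O)(OC)OC | intermediate
24 | ring-closed dihydroxy acid: ten-membered ring with the C5=C6 methyl enoate, free 7-, 8- and 9-OH, C19 carboxylic acid | COC(=O)/C1=C/[C@H](O)[C@@](O)([C@@H](C)C(O)=O)[C@H](O)[C@H]2[C@@H](C)[C@H](OC(C)=O)C[C@H](OC(C)=O)[C@]2(C)[C@H](OC(C)=O)CC1 | intermediate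
25 | 9-O-deacetyl target (7,19-lactone, free 8- and 9-OH, acetates on C2, C12, C14) | COC(=O)/C1=C/[C@@H]2OC(=O)[C@H](C)[C@@]2(O)[C@H](O)[C@H]2[C@@H](C)[C@H](OC(C)=O)C[C@H](OC(C)=O)[C@]2(C)[C@H](OC(C)=O)CC1 | intermediate
26 | CNP0230222.1: briarane with C16 methyl ester, 5(6)E-alkene, 7,19-lactone, 8-OH, acetates on C2, C9, C12, C14; (1S,2R,7S,8S,9R,10S,11R,12R,14S,17R) | COC(=O)/C1=C/[C@@H]2OC(=O)[C@H](C)[C@@]2(O)[C@H](OC(C)=O)[C@H]2[C@@H](C)[C@H](OC(C)=O)C[C@H](OC(C)=O)[C@]2(C)[C@H](OC(C)=O)CC1 | target

**Step count and risks**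

Total step count: 16. Longest linear sequence: 15 steps (steps 1–9 and 11–16); step 10 is a one-step side branch.

Steps most likely to fail:

1. Step 15 (ring closure and lactonisation). Closure of the strained ten-membered ring may lose to intermolecular olefination. Under base the open α-hydroxy aldehyde may epimerise at C7, or the released O9 alkoxide may add back to C6 of the new enoate. Lactonisation may also engage O9 instead of O7. Fallback by olefin metathesis with the lactone formed before the ring: it sets out from 22. Olefination of the phosphonate with paraformaldehyde (K2CO3, THF, reflux) should give the α-methylene ester F1. CF3CO2H/H2O should then give the lactol acid F2. Methylenation of the lactol with salt-free Ph3P=CH2 (−78 → 0 °C) and acid-mediated lactonisation onto O7 should give the vinyl lactone F3. Ring-closing metathesis of F3 (second-generation Hoveyda–Grubbs catalyst, PhMe, 80 °C, high dilution), with the lactone restricting the chain, should give 25, where the route is rejoined.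

2. Step 11 (Mukaiyama aldol). The hindered tetrasubstituted enol ether may discriminate poorly between the two open transition states, so that the C2 carbinol forms as a mixture. Fallback that sets C2 by directed reduction instead: it sets out from 19 taken as a mixture of C2 epimers. Dess–Martin oxidation should give the C2,C14-diketone F4. Anhydrous Me3NO (THF, 60 °C) should oxidise the boronate to the 12-hydroxy diketone F5 without hydroxide, which would cleave the non-enolisable 1,3-diketone. Et2BOMe/NaBH4 at −78 °C should reduce only the C14 carbonyl activated in the boron chelate of the C12 hydroxyl, giving the cis-1,3-diol ketone F6. A second Et2BOMe/NaBH4 reduction, now relayed from the C14 hydroxyl to the C2 carbonyl (1,3-syn), should give 21, where the route is rejoined.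

3. Step 6 (cycloaddition). The β-boryl acrylate may be too unreactive toward the crowded diene, so that Lewis-acid-induced loss of the dienol silyl ether or open-chain Mukaiyama–Michael addition outruns ring closure, or endo control erodes at the congested C10/C1 end. Fallback with an aldehyde dienophile under neutral conditions: it sets out from 10 and 11. i-Bu2AlH reduction of 11 should give the allylic alcohol F7, and MnO2 oxidation the enal F8. F8 and diene 10 in PhMe at 60 °C without Lewis acid should give the aldehyde cycloadduct F9 through the same endo transition state. NaBH4 (EtOH/THF, −20 °C) should reduce F9 to 13, where the route is rejoined (step 7 is then not needed).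

**Further compounds**

F1 | step 15 | α-methylene ester: 22 with CH2CH2C(=CH2)CO2CH3 in place of the phosphonoacetate terminus | CC(C)(C)OC(=O)[C@H](C)[C@@]1(O[Si](CC)(CC)CC)[C@H](O[C@@H]2OC(C)(C)O[C@@H]21)[C@H]1[C@@H](C)[C@H](OC(C)=O)C[C@H](OC(C)=O)[C@]1(C)[C@H](OC(C)=O)CCC(=C)C(=O)OC
F2 | step 15 | lactol acid of F1 (C6 hemiacetal, free C7–OH and C8–OH, C19 acid) | OC(=O)[C@H](C)[C@@]1(O)[C@H](OC(O)[C@@H]1O)[C@H]1[C@@H](C)[C@H](OC(C)=O)C[C@H](OC(C)=O)[C@]1(C)[C@H](OC(C)=O)CCC(=C)C(=O)OC
F3 | step 15 | vinyl lactone: 7,19-lactone with vinyl (C6) on C7, free 8- and 9-OH, α-methylene ester terminus | C=C[C@@H]1OC(=O)[C@H](C)[C@@]1(O)[C@H](O)[C@H]1[C@@H](C)[C@H](OC(C)=O)C[C@H](OC(C)=O)[C@]1(C)[C@H](OC(C)=O)CCC(=C)C(=O)OC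
F4 | step 11 | C2,C14-diketone of 19 (boronate intact) | CC(C)(C)OC(=O)[C@H](C)[C@@]1(O[Si](CC)(CC)CC)[C@H](O[C@@H]2OC(C)(C)O[C@@H]21)[C@H]1[C@@H](C)[C@H](B2OC(C)(C)C(C)(C)O2)CC(=O)[C@]1(C)C(=O)CCC(C(=O)OC)P(=O)(OC)OC
F5 | step 11 | 12α-hydroxy C2,C14-diketone | CC(C)(C)OC(=O)[C@H](C)[C@@]1(O[Si](CC)(CC)CC)[C@H](O[C@@H]2OC(C)(C)O[C@@H]21)[C@H]1[C@@H](C)[C@H](O)CC(=O)[C@]1(C)C(=O)CCC(C(=O)OC)P(=O)(OC)OC
F6 | step 11 | 12α,14α-diol with C2 ketone | CC(C)(C)OC(=O)[C@H](C)[C@@]1(O[Si](CC)(CC)CC)[C@H](O[C@@H]2OC(C)(C)O[C@@H]21)[C@H]1[C@@H](C)[C@H](O)C[C@H](O)[C@]1(C)C(=O)CCC(C(=O)OC)P(=O)(OC)OC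
F7 | step 6 | (2E)-3-(4,4,5,5-tetramethyl-1,3,2-dioxaborolan-2-yl)prop-2-en-1-ol | OC/C=C/B1OC(C)(C)C(C)(C)O1
F8 | step 6 | (2E)-3-(4,4,5,5-tetramethyl-1,3,2-dioxaborolan-2-yl)prop-2-enal | O=C/C=C/B1OC(C)(C)C(C)(C)O1
F9 | step 6 | aldehyde cycloadduct: as 12 with CHO on C11 (β) | CC(C)(C)OC(=O)[C@H](C)[C@@]1(O[Si](CC)(CC)CC)[C@H](O[C@@H]2OC(C)(C)O[C@@H]21)[C@H]1[C@@H](C=O)[C@H](B2OC(C)(C)C(C)(C)O2)CC(O[Si](CC)(CC)CC)=C1C
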